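**Strategy.** The route rests on cutting ring A (the prenylated ring; carotenoid numbering) between C4, the ring CH2 next to the olefin, and C5, the methyl-bearing olefinic carbon. The open precursor is an ethyl ketone in which C6 is the carbonyl, C5 its only enolisable α-carbon (C1 is the quaternary gem-dimethyl carbon) and C4 a primary iodide; its C2 stereocentre comes from a catalytic asymmetric Mukaiyama–Michael addition. In one operation the key step closes the ring by enolate C-alkylation and traps the same α-position as the C5=C6 enol triflate, the handle for Stille and Horner–Wadsworth–Emmons chain assembly. Ring B is built alike from the enantiomeric adduct.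

Key step: step 6

Assumption: one antipode of the IDPi catalyst is taken to give the (4R) adduct 4 and the other the (4S) adduct 26; which serves in step 1 and which in step 11 is fixed in a first screen.

Step 1
Reactants: 1 5,6-dihydro-2H-pyran-2-one; 2 1-methoxy-2-methyl-1-(trimethylsilyloxy)prop-1-ene
Product: 4 methyl 2-methyl-2-[(4R)-2-oxooxan-4-yl]propanoate, via silyl ketene acetal 3 (not isolated)
Conditions: IDPi acid catalyst (BINOL-derived N-triflyl imidodiphosphorimidate, 2 mol %; whichever enantiomer gives the (4R) adduct), 2 (1.5 equiv), PhMe, −60 °C; then 1 M HCl, THF, 0 °C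
Reagents that add atoms: 2, 1-methoxy-2-methyl-1-(trimethylsilyloxy)prop-1-ene, COC(O[Si](C)(C)C)=C(C)C
Why: Catalytic asymmetric Mukaiyama–Michael addition: the silylium ion pair formed from the IDPi acid and 2 activates the lactone carbonyl, the confined chiral anion should steer the fully substituted ketene acetal carbon to one enantiotopic face of C4 and so set the (4R) centre (future C2 of ring A) next to the new quaternary carbon, and hydrolysis of 3 gives 4.

Step 2
Reactants: 4 methyl 2-methyl-2-[(4R)-2-oxooxan-4-yl]propanoate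
Product: 5 methyl 2-[(4R)-2-hydroxyoxan-4-yl]-2-methylpropanoate (lactol, anomer mixture)
Conditions: i-Bu2AlH (1.1 equiv), CH2Cl2, −78 °C; Rochelle salt work-up
Reagents that add atoms: none
Why: Partial reduction of a lactone to the lactol through a tetrahedral aluminate that is stable at −78 °C; the methyl ester flanked by the quaternary carbon should react far more slowly and the stereocentre is untouched.

Step 3
Reactants: 5 methyl 2-[(4R)-2-hydroxyoxan-4-yl]-2-methylpropanoate; 6 isopropyltriphenylphosphonium iodide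
Product: 8 (4S)-3,3-dimethyl-4-(3-methylbut-2-en-1-yl)oxan-2-one, via hydroxy ester 7 (not isolated)
Conditions: 6 (2.5 equiv), KN(SiMe3)2 (2.4 equiv), THF, 0 °C → rt; then PPTS (10 mol %), PhMe, 80 °C on the crude alcohol
Reagents that add atoms: 6, isopropyltriphenylphosphonium iodide, CC(C)[P+](c1ccccc1)(c1ccccc1)c1ccccc1.[I-]
Why: Wittig olefination of the open hydroxy aldehyde form of the lactol with the non-stabilised isopropylidene ylide installs the prenyl group (symmetrical olefin terminus, no E/Z issue), and the freed δ-hydroxyl then lactonises onto the gem-dimethyl ester (Thorpe–Ingold-assisted transesterification), tying C6 and the C4 oxygen into one ring without touching the stereocentre.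

Step 4
Reactants: 8 (4S)-3,3-dimethyl-4-(3-methylbut-2-en-1-yl)oxan-2-one; 9 ethyllithium
Product: 10 (5S)-5-(2-hydroxyethyl)-4,4,8-trimethylnon-7-en-3-one (in equilibrium with its cyclic hemiketal)
Conditions: EtLi (1.2 equiv), Et2O, −78 °C; then aq. NH4Cl, −78 °C → rt
Reagents that add atoms: 9, ethyllithium, [Li]CC
Why: Mono-addition of an alkyllithium to a lactone: the α-quaternary lactone cannot enolise and the lithium lactolate is stable at −78 °C, so a single ethyl group should be delivered and work-up releases the ethyl ketone (C6 with C5 as its CH2) together with the C4 hydroxyl.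

Step 5
Reactants: 10 (5S)-5-(2-hydroxyethyl)-4,4,8-trimethylnon-7-en-3-one; 11 iodine
Product: 12 (5S)-5-(2-iodoethyl)-4,4,8-trimethylnon-7-en-3-one
Conditions: I2 (1.3 equiv), PPh3 (1.3 equiv), imidazole (2.5 equiv), CH2Cl2, 0 °C → rt
Reagents that add atoms: 11, iodine, II
Why: Appel-type iodination converts the primary alcohol of the open hydroxy ketone form into the primary iodide by SN2; the hindered ketone, the trisubstituted olefin and the β-stereocentre are inert.

Step 6
Reactants: 12 (5S)-5-(2-iodoethyl)-4,4,8-trimethylnon-7-en-3-one; 13 N-phenylbis(trifluoromethanesulfonimide)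
Product: 15 (5R)-2,6,6-trimethyl-5-(3-methylbut-2-en-1-yl)cyclohex-1-en-1-yl trifluoromethanesulfonate, via cyclohexanone 14 (not isolated)
Conditions: KN(SiMe3)2 (1.05 equiv), THF, −78 → 0 °C; then KN(SiMe3)2 (1.3 equiv), −78 → 0 °C; PhNTf2 (1.4 equiv), 0 °C → rt
Reagents that add atoms: 13, N-phenylbis(trifluoromethanesulfonimide), O=S(=O)(N(c1ccccc1)S(=O)(=O)C(F)(F)F)C(F)(F)F
Why: KN(SiMe3)2 removes a proton from the ethyl CH2 (future C5), the only enolisable position because the other α-carbon (C1) is the quaternary gem-dimethyl carbon, and the potassium enolate displaces the primary iodide at C4 in an intramolecular SN2 C-alkylation that forms the C4–C5 bond and ring A. The closest known reaction type is the base-mediated cyclisation of 6-halo-3,3-dimethylalkan-2-ones to 2,2-dimethylcyclohexanones; the ring closes in the 6-(enolendo)-exo-tet mode, which is stereoelectronically allowed and, unlike the five-membered case, favours C- over O-alkylation, with the gem-dimethyl group adding a Thorpe–Ingold push. The new stereocentre at C5 forms under substrate control as an inconsequential epimer mixture, because the second deprotonation at this same carbon and O-sulfonylation with PhNTf2 turn it into the sp2 carbon of the C5=C6 enol triflate. The C2 stereocentre is β to the carbonyl and not enolisable, so it cannot epimerise. The selectivities needed are regiocontrol in both enolisations (secured by quaternary C1), C- versus O-alkylation (ring size and the soft iodide) and substitution over elimination (primary iodide, intramolecular delivery).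

Step 7
Reactants: 16 (2E)-3-methylpent-2-en-4-yn-1-ol; 17 triethyl phosphite
Product: 19 diethyl [(2E)-3-methylpent-2-en-4-yn-1-yl]phosphonate, via allylic bromide 18 (not isolated)
Conditions: PBr3 (0.4 equiv), pyridine (cat.), Et2O, −10 °C; then P(OEt)3 (3 equiv), 90 °C
Reagents that add atoms: 17, triethyl phosphite, CCOP(OCC)OCC
Why: Bromination of the primary allylic alcohol followed by Michaelis–Arbuzov reaction of the crude bromide; attack at the primary carbon keeps the (E)-enyne intact.

Step 8
Reactants: 19 diethyl [(2E)-3-methylpent-2-en-4-yn-1-yl]phosphonate; 20 tributyltin hydride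
Product: 21 diethyl [(2E,4E)-3-methyl-5-(tributylstannyl)penta-2,4-dien-1-yl]phosphonate
Conditions: Bu3SnH (1.2 equiv), PdCl2(PPh3)2 (2 mol %), THF, 0 °C → rt
Reagents that add atoms: 20, tributyltin hydride, CCCC[SnH](CCCC)CCCC
Why: Palladium-catalysed syn-hydrostannation of the terminal alkyne of a conjugated enyne should place tin on the terminal carbon, so the (4E) geometry follows from the syn addition and the (2E) geometry from the starting enyne.

Step 9
Reactants: 15 (5R)-2,6,6-trimethyl-5-(3-methylbut-2-en-1-yl)cyclohex-1-en-1-yl trifluoromethanesulfonate; 21 diethyl [(2E,4E)-3-methyl-5-(tributylstannyl)penta-2,4-dien-1-yl]phosphonate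
Product: 22 diethyl {(2E,4E)-3-methyl-5-[(5R)-2,6,6-trimethyl-5-(3-methylbut-2-en-1-yl)cyclohex-1-en-1-yl]penta-2,4-dien-1-yl}phosphonate
Conditions: Pd2(dba)3 (2.5 mol %), AsPh3 (20 mol %), NMP, 60 °C, dark
Reagents that add atoms: 21, diethyl [(2E,4E)-3-methyl-5-(tributylstannyl)penta-2,4-dien-1-yl]phosphonate, CCCC[Sn](CCCC)(CCCC)/C=C/C(C)=C/CP(=O)(OCC)OCC
Why: Stille cross-coupling of a hindered tetrasubstituted enol triflate with an (E)-alkenylstannane under ligand-accelerated conditions (zerovalent palladium, AsPh3, NMP), a combination established for 2,6,6-trimethylcyclohexenyl triflate; it forms the C6–C7 bond with retention of olefin geometry.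

Step 10
Reactants: 22 diethyl {(2E,4E)-3-methyl-5-[(5R)-2,6,6-trimethyl-5-(3-methylbut-2-en-1-yl)cyclohex-1-en-1-yl]penta-2,4-dien-1-yl}phosphonate; 23 (2E,4E,6E)-2,7-dimethylocta-2,4,6-trienedial
Product: 24 (2E,4E,6E,8E,10E,12E)-2,7,11-trimethyl-13-[(5R)-2,6,6-trimethyl-5-(3-methylbut-2-en-1-yl)cyclohex-1-en-1-yl]trideca-2,4,6,8,10,12-hexaenal
Conditions: NaN(SiMe3)2 (1.05 equiv), THF, −78 °C; anion added to 23 (3 equiv), THF, −78 → 0 °C, dark
Reagents that add atoms: 23, (2E,4E,6E)-2,7-dimethylocta-2,4,6-trienedial, O=C/C(C)=C/C=C/C=C(C)/C=O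
Why: Horner–Wadsworth–Emmons olefination of the allylic phosphonate anion with one formyl group of the symmetrical dialdehyde (excess dialdehyde and inverse addition suppress double condensation) should form the C11=C12 bond with the E preference of stabilised phosphonate anions.

Step 11
Reactants: 1 5,6-dihydro-2H-pyran-2-one; 2 1-methoxy-2-methyl-1-(trimethylsilyloxy)prop-1-ene
Product: 26 methyl 2-methyl-2-[(4S)-2-oxooxan-4-yl]propanoate, via silyl ketene acetal 25 (not isolated)
Conditions: IDPi acid catalyst (2 mol %; whichever enantiomer gives the (4S) adduct), 2 (1.5 equiv), PhMe, −60 °C; then 1 M HCl, THF, 0 °C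
Reagents that add atoms: 2, 1-methoxy-2-methyl-1-(trimethylsilyloxy)prop-1-ene, COC(O[Si](C)(C)C)=C(C)C
Why: The same catalytic asymmetric Mukaiyama–Michael addition as in step 1; the mirror-image catalyst should deliver the ketene acetal carbon to the opposite face of C4 and set the (4S) centre, the future C2′ of ring B.

Step 12
Reactants: 26 methyl 2-methyl-2-[(4S)-2-oxooxan-4-yl]propanoate
Product: 27 methyl 2-[(4S)-2-hydroxyoxan-4-yl]-2-methylpropanoate (lactol, anomer mixture)
Conditions: i-Bu2AlH (1.1 equiv), CH2Cl2, −78 °C; Rochelle salt work-up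
Reagents that add atoms: none
Why: Partial i-Bu2AlH reduction of the lactone to the lactol as in step 2; the hindered ester and the stereocentre are untouched.

Step 13
Reactants: 27 methyl 2-[(4S)-2-hydroxyoxan-4-yl]-2-methylpropanoate; 28 methyltriphenylphosphonium bromide
Product: 30 (4R)-3,3-dimethyl-4-(prop-2-en-1-yl)oxan-2-one, via hydroxy ester 29 (not isolated)
Conditions: 28 (2.5 equiv), KN(SiMe3)2 (2.4 equiv), THF, 0 °C → rt; then PPTS (10 mol %), PhMe, 80 °C on the crude alcohol
Reagents that add atoms: 28, methyltriphenylphosphonium bromide, C[P+](c1ccccc1)(c1ccccc1)c1ccccc1.[Br-]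
Why: Wittig methylenation of the open hydroxy aldehyde form of the lactol gives the allyl group (handle for the ring B side chain), and acid-catalysed lactonisation of the freed δ-hydroxyl onto the gem-dimethyl ester follows as in step 3.

Step 14
Reactants: 30 (4R)-3,3-dimethyl-4-(prop-2-en-1-yl)oxan-2-one; 9 ethyllithium
Product: 31 (5R)-5-(2-hydroxyethyl)-4,4-dimethyloct-7-en-3-one (in equilibrium with its cyclic hemiketal)
Conditions: EtLi (1.2 equiv), Et2O, −78 °C; then aq. NH4Cl, −78 °C → rt
Reagents that add atoms: 9, ethyllithium, [Li]CC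
Why: Mono-addition of ethyllithium to the non-enolisable α-quaternary lactone through a stable lithium lactolate, as in step 4.

Step 15
Reactants: 31 (5R)-5-(2-hydroxyethyl)-4,4-dimethyloct-7-en-3-one; 11 iodine
Product: 32 (5R)-5-(2-iodoethyl)-4,4-dimethyloct-7-en-3-one
Conditions: I2 (1.3 equiv), PPh3 (1.3 equiv), imidazole (2.5 equiv), CH2Cl2, 0 °C → rt
Reagents that add atoms: 11, iodine, II
Why: Appel-type iodination of the primary alcohol by SN2 as in step 5; the terminal olefin is inert.

Step 16
Reactants: 32 (5R)-5-(2-iodoethyl)-4,4-dimethyloct-7-en-3-one; 13 N-phenylbis(trifluoromethanesulfonimide)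
Product: 34 (5S)-2,6,6-trimethyl-5-(prop-2-en-1-yl)cyclohex-1-en-1-yl trifluoromethanesulfonate, via cyclohexanone 33 (not isolated)
Conditions: KN(SiMe3)2 (1.05 equiv), THF, −78 → 0 °C; then KN(SiMe3)2 (1.3 equiv), −78 → 0 °C; PhNTf2 (1.4 equiv), 0 °C → rt
Reagents that add atoms: 13, N-phenylbis(trifluoromethanesulfonimide), O=S(=O)(N(c1ccccc1)S(=O)(=O)C(F)(F)F)C(F)(F)F
Why: Intramolecular ketone enolate C-alkylation in the 6-(enolendo)-exo-tet mode followed by O-triflation of the regiodefined enolate, exactly as in step 6; it forms the C4′–C5′ bond of ring B, the C5′ epimers converge in the enol triflate and the C2′ centre is not enolisable.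

Step 17
Reactants: 34 (5S)-2,6,6-trimethyl-5-(prop-2-en-1-yl)cyclohex-1-en-1-yl trifluoromethanesulfonate; 35 2-methylidenepropane-1,3-diol
Product: 36 (5S)-5-[4-hydroxy-3-(hydroxymethyl)but-2-en-1-yl]-2,6,6-trimethylcyclohex-1-en-1-yl trifluoromethanesulfonate
Conditions: second-generation Hoveyda–Grubbs catalyst RuCl2(H2IMes)(=CH-C6H4-2-O-i-Pr) (5 mol %), 35 (5 equiv), CH2Cl2, 40 °C
Reagents that add atoms: 35, 2-methylidenepropane-1,3-diol, C=C(CO)CO
Why: Olefin cross-metathesis between the terminal allyl olefin and an excess of the 1,1-disubstituted partner releases ethene; the partner is symmetrical, so the new trisubstituted olefin has no E/Z issue, and the tetrasubstituted enol triflate is inert to the ruthenium carbene.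

Step 18
Reactants: 36 (5S)-5-[4-hydroxy-3-(hydroxymethyl)but-2-en-1-yl]-2,6,6-trimethylcyclohex-1-en-1-yl trifluoromethanesulfonate; 21 diethyl [(2E,4E)-3-methyl-5-(tributylstannyl)penta-2,4-dien-1-yl]phosphonate
Product: 37 diethyl {(2E,4E)-5-[(5S)-5-[4-hydroxy-3-(hydroxymethyl)but-2-en-1-yl]-2,6,6-trimethylcyclohex-1-en-1-yl]-3-methylpenta-2,4-dien-1-yl}phosphonate
Conditions: Pd2(dba)3 (2.5 mol %), AsPh3 (20 mol %), NMP, 60 °C, dark
Reagents that add atoms: 21, diethyl [(2E,4E)-3-methyl-5-(tributylstannyl)penta-2,4-dien-1-yl]phosphonate, CCCC[Sn](CCCC)(CCCC)/C=C/C(C)=C/CP(=O)(OCC)OCC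
Why: Stille cross-coupling as in step 9; the neutral conditions tolerate the free allylic diol and the stannane geometry is retained.

Step 19
Reactants: 37 diethyl {(2E,4E)-5-[(5S)-5-[4-hydroxy-3-(hydroxymethyl)but-2-en-1-yl]-2,6,6-trimethylcyclohex-1-en-1-yl]-3-methylpenta-2,4-dien-1-yl}phosphonate; 24 (2E,4E,6E,8E,10E,12E)-2,7,11-trimethyl-13-[(5R)-2,6,6-trimethyl-5-(3-methylbut-2-en-1-yl)cyclohex-1-en-1-yl]trideca-2,4,6,8,10,12-hexaenal
Product: 38 (all-E)-(2R,2′S)-2′-[4-hydroxy-3-(hydroxymethyl)but-2-en-1-yl]-2-(3-methylbut-2-en-1-yl)-β,β-carotene (CNP0213288.1)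
Conditions: 37 (1.15 equiv), NaN(SiMe3)2 (3.4 equiv), THF, −78 → −40 °C; then 24, −78 → 0 °C, dark; crystallisation of the all-E isomer
Reagents that add atoms: 24, (2E,4E,6E,8E,10E,12E)-2,7,11-trimethyl-13-[(5R)-2,6,6-trimethyl-5-(3-methylbut-2-en-1-yl)cyclohex-1-en-1-yl]trideca-2,4,6,8,10,12-hexaenal, O=C/C(C)=C/C=C/C=C(C)/C=C/C=C(C)/C=C/C1=C(C)CC[C@H](CC=C(C)C)C1(C)C
Why: Horner–Wadsworth–Emmons olefination in which the base deprotonates the two hydroxyls and the phosphonate, and the carbanion condenses with the polyenal to form the C11′=C12′ bond with E preference, completing the all-E nonaene; both ring stereocentres are remote from any acidic site.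

**Compound list**

1 | 5,6-dihydro-2H-pyran-2-one | O=C1C=CCCO1 | starting material
2 | 1-methoxy-2-methyl-1-(trimethylsilyloxy)prop-1-ene | COC(O[Si](C)(C)C)=C(C)C | starting material
3 | methyl 2-methyl-2-[(4R)-6-(trimethylsilyloxy)-3,4-dihydro-2H-pyran-4-yl]propanoate | COC(=O)C(C)(C)[C@@H]1CCOC(O[Si](C)(C)C)=C1 | intermediate
4 | methyl 2-methyl-2-[(4R)-2-oxooxan-4-yl]propanoate | COC(=O)C(C)(C)[C@H]1CC(=O)OCC1 | intermediate
5 | methyl 2-[(4R)-2-hydroxyoxan-4-yl]-2-methylpropanoate (anomer mixture) | COC(=O)C(C)(C)[C@H]1CC(O)OCC1 | intermediate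
6 | isopropyltriphenylphosphonium iodide | CC(C)[P+](c1ccccc1)(c1ccccc1)c1ccccc1.[I-] | starting material
7 | methyl (3S)-3-(2-hydroxyethyl)-2,2,6-trimethylhept-5-enoate | COC(=O)C(C)(C)[C@@H](CC=C(C)C)CCO | intermediate
8 | (4S)-3,3-dimethyl-4-(3-methylbut-2-en-1-yl)oxan-2-one | O=C1OCC[C@H](CC=C(C)C)C1(C)C | intermediate
9 | ethyllithium | [Li]CC | starting material
10 | (5S)-5-(2-hydroxyethyl)-4,4,8-trimethylnon-7-en-3-one | CCC(=O)C(C)(C)[C@@H](CC=C(C)C)CCO | intermediate
11 | iodine | II | starting material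
12 | (5S)-5-(2-iodoethyl)-4,4,8-trimethylnon-7-en-3-one | CCC(=O)C(C)(C)[C@@H](CC=C(C)C)CCI | intermediate
13 | N-phenylbis(trifluoromethanesulfonimide) | O=S(=O)(N(c1ccccc1)S(=O)(=O)C(F)(F)F)C(F)(F)F | starting material
14 | (3R)-2,2,6-trimethyl-3-(3-methylbut-2-en-1-yl)cyclohexan-1-one (C6 epimers) | O=C1C(C)CC[C@H](CC=C(C)C)C1(C)C | intermediate
15 | (5R)-2,6,6-trimethyl-5-(3-methylbut-2-en-1-yl)cyclohex-1-en-1-yl trifluoromethanesulfonate | CC1=C(OS(=O)(=O)C(F)(F)F)C(C)(C)[C@@H](CC=C(C)C)CC1 | intermediate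
16 | (2E)-3-methylpent-2-en-4-yn-1-ol | C#C/C(C)=C/CO | starting material
17 | triethyl phosphite | CCOP(OCC)OCC | starting material
18 | (3E)-5-bromo-3-methylpent-3-en-1-yne | C#C/C(C)=C/CBr | intermediate
19 | diethyl [(2E)-3-methylpent-2-en-4-yn-1-yl]phosphonate | C#C/C(C)=C/CP(=O)(OCC)OCC | intermediate
20 | tributyltin hydride | CCCC[SnH](CCCC)CCCC | starting material
21 | diethyl [(2E,4E)-3-methyl-5-(tributylstannyl)penta-2,4-dien-1-yl]phosphonate | CCCC[Sn](CCCC)(CCCC)/C=C/C(C)=C/CP(=O)(OCC)OCC | intermediate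
22 | diethyl {(2E,4E)-3-methyl-5-[(5R)-2,6,6-trimethyl-5-(3-methylbut-2-en-1-yl)cyclohex-1-en-1-yl]penta-2,4-dien-1-yl}phosphonate | CCOP(=O)(OCC)C/C=C(C)/C=C/C1=C(C)CC[C@H](CC=C(C)C)C1(C)C | intermediate
23 | (2E,4E,6E)-2,7-dimethylocta-2,4,6-trienedial | O=C/C(C)=C/C=C/C=C(C)/C=O | starting material
24 | (2E,4E,6E,8E,10E,12E)-2,7,11-trimethyl-13-[(5R)-2,6,6-trimethyl-5-(3-methylbut-2-en-1-yl)cyclohex-1-en-1-yl]trideca-2,4,6,8,10,12-hexaenal | O=C/C(C)=C/C=C/C=C(C)/C=C/C=C(C)/C=C/C1=C(C)CC[C@H](CC=C(C)C)C1(C)C | intermediate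
25 | methyl 2-methyl-2-[(4S)-6-(trimethylsilyloxy)-3,4-dihydro-2H-pyran-4-yl]propanoate | COC(=O)C(C)(C)[C@H]1CCOC(O[Si](C)(C)C)=C1 | intermediate
26 | methyl 2-methyl-2-[(4S)-2-oxooxan-4-yl]propanoate | COC(=O)C(C)(C)[C@@H]1CC(=O)OCC1 | intermediate
27 | methyl 2-[(4S)-2-hydroxyoxan-4-yl]-2-methylpropanoate (anomer mixture) | COC(=O)C(C)(C)[C@@H]1CC(O)OCC1 | intermediate
28 | methyltriphenylphosphonium bromide | C[P+](c1ccccc1)(c1ccccc1)c1ccccc1.[Br-] | starting material
29 | methyl (3R)-3-(2-hydroxyethyl)-2,2-dimethylhex-5-enoate | COC(=O)C(C)(C)[C@H](CC=C)CCO | intermediate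
30 | (4R)-3,3-dimethyl-4-(prop-2-en-1-yl)oxan-2-one | O=C1OCC[C@@H](CC=C)C1(C)C | intermediate
31 | (5R)-5-(2-hydroxyethyl)-4,4-dimethyloct-7-en-3-one | CCC(=O)C(C)(C)[C@H](CC=C)CCO | intermediate
32 | (5R)-5-(2-iodoethyl)-4,4-dimethyloct-7-en-3-one | CCC(=O)C(C)(C)[C@H](CC=C)CCI | intermediate
33 | (3S)-2,2,6-trimethyl-3-(prop-2-en-1-yl)cyclohexan-1-one (C6 epimers) | O=C1C(C)CC[C@@H](CC=C)C1(C)C | intermediate
34 | (5S)-2,6,6-trimethyl-5-(prop-2-en-1-yl)cyclohex-1-en-1-yl trifluoromethanesulfonate | CC1=C(OS(=O)(=O)C(F)(F)F)C(C)(C)[C@H](CC=C)CC1 | intermediate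
35 | 2-methylidenepropane-1,3-diol | C=C(CO)CO | starting material
36 | (5S)-5-[4-hydroxy-3-(hydroxymethyl)but-2-en-1-yl]-2,6,6-trimethylcyclohex-1-en-1-yl trifluoromethanesulfonate | CC1=C(OS(=O)(=O)C(F)(F)F)C(C)(C)[C@H](CC=C(CO)CO)CC1 | intermediate
37 | diethyl {(2E,4E)-5-[(5S)-5-[4-hydroxy-3-(hydroxymethyl)but-2-en-1-yl]-2,6,6-trimethylcyclohex-1-en-1-yl]-3-methylpenta-2,4-dien-1-yl}phosphonate | CCOP(=O)(OCC)C/C=C(C)/C=C/C1=C(C)CC[C@@H](CC=C(CO)CO)C1(C)C | intermediate
38 | (all-E)-(2R,2′S)-2′-[4-hydroxy-3-(hydroxymethyl)but-2-en-1-yl]-2-(3-methylbut-2-en-1-yl)-β,β-carotene (CNP0213288.1) | CC(C)=CC[C@H]1CCC(C)=C(/C=C/C(C)=C/C=C/C(C)=C/C=C/C=C(C)/C=C/C=C(C)/C=C/C2=C(C)CC[C@@H](CC=C(CO)CO)C2(C)C)C1(C)C | target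

**Totals.** Total step count: 19. Longest linear sequence: 9 steps (steps 1–6, 9, 10, 19; equally steps 11–19).

**Three steps most likely to fail**

1. Step 1 (and its mirror image, step 11). The Mukaiyama–Michael addition may stall on the weakly electrophilic lactone, or the catalyst may discriminate the two faces of C4 poorly. Fallback: setting out from 1, the lithium enolate of methyl isobutyrate (LiN(i-Pr)2, THF, −78 °C) is added in a Michael reaction to give racemic methyl 2-methyl-2-(2-oxooxan-4-yl)propanoate F1, and its enantiomers are separated by preparative chromatography on a chiral stationary phase. Ring A needs the (4R) and ring B the (4S) antipode, so both halves are used, and the route is rejoined at 4 and at 26.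

2. Step 17. The cross-metathesis may give low conversion because the 1,1-disubstituted diol is a sluggish partner, with self-metathesis of 34 and olefin migration competing. Fallback: setting out from 34, oxidative cleavage of the terminal olefin (OsO4 cat., NaIO4, 2,6-lutidine, dioxane–H2O) gives {(1S)-2,2,4-trimethyl-3-[(trifluoromethanesulfonyl)oxy]cyclohex-3-en-1-yl}acetaldehyde F2. Knoevenagel condensation with dimethyl malonate (TiCl4, pyridine, THF, 0 °C) gives dimethyl 2-(2-{(1S)-2,2,4-trimethyl-3-[(trifluoromethanesulfonyl)oxy]cyclohex-3-en-1-yl}ethylidene)propanedioate F3, and reduction of both esters with i-Bu2AlH (CH2Cl2, −78 → 0 °C) comes back to the route at 36.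

3. Step 19. The olefination through a trianion may suffer from poor solubility of the dialkoxide and from erosion of the all-E geometry under strongly basic conditions. Fallback: setting out from 24, the Horner–Wadsworth–Emmons reaction is run with the hydroxyl-free stannyl phosphonate 21 (NaN(SiMe3)2, THF, −78 → 0 °C) to give tributyl{(1E,3E,5E,7E,9E,11E,13E,15E,17E)-3,7,12,16-tetramethyl-18-[(5R)-2,6,6-trimethyl-5-(3-methylbut-2-en-1-yl)cyclohex-1-en-1-yl]octadeca-1,3,5,7,9,11,13,15,17-nonaen-1-yl}stannane F4. The last bond is then formed between C6′ and C7′ by a base-free Stille coupling of this stannane with the unprotected triflate 36 (Pd2(dba)3, AsPh3, NMP, 50 °C), which comes back to the route at 38.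

**Further compounds**

F1 | step 1 | racemic methyl 2-methyl-2-(2-oxooxan-4-yl)propanoate | COC(=O)C(C)(C)C1CC(=O)OCC1
F2 | step 17 | {(1S)-2,2,4-trimethyl-3-[(trifluoromethanesulfonyl)oxy]cyclohex-3-en-1-yl}acetaldehyde | CC1=C(OS(=O)(=O)C(F)(F)F)C(C)(C)[C@H](CC=O)CC1
F3 | step 17 | dimethyl 2-(2-{(1S)-2,2,4-trimethyl-3-[(trifluoromethanesulfonyl)oxy]cyclohex-3-en-1-yl}ethylidene)propanedioate | CC1=C(OS(=O)(=O)C(F)(F)F)C(C)(C)[C@H](CC=C(C(=O)OC)C(=O)OC)CC1
F4 | step 19 | tributyl{(1E,3E,5E,7E,9E,11E,13E,15E,17E)-3,7,12,16-tetramethyl-18-[(5R)-2,6,6-trimethyl-5-(3-methylbut-2-en-1-yl)cyclohex-1-en-1-yl]octadeca-1,3,5,7,9,11,13,15,17-nonaen-1-yl}stannane | CCCC[Sn](CCCC)(CCCC)/C=C/C(C)=C/C=C/C(C)=C/C=C/C=C(C)/C=C/C=C(C)/C=C/C1=C(C)CC[C@H](CC=C(C)C)C1(C)C
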